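**Strategy**

The upper pyran ring (ring C: O1, C2, C3, C4, C4a, C8a) is cut at O1–C2 and C3–C4. Because C4 is benzylic and ortho to O1 on ring A, O1–C8a–C4a–C4 is a latent ortho-quinone methide, while C2–C3 with ring B is the enol form of an aryl methyl ketone. A chiral phosphoric acid joins quinone methide 14, released from benzhydrol 8 that already carries the whole gallocatechin unit, with enamide 13 in a formal hetero-[4+2] addition that closes ring C and sets C4. Hydroboration anti to the C4 aryl then sets C2 and C3. A bromine at C8 of ring D directs the linkage to C6 and leaves in the final hydrogenolysis.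

Key step: step 7

Remark: flavan numbering is used; the upper unit has rings A, B and C, the gallocatechin unit has rings D (benzo ring), E (pyrogallol ring) and F (pyran ring), and (+)-gallocatechin (2R,3S), aldehyde 5 and aldehyde 9 are taken as purchased.

**Route**

Step 1
Reactants: 1 (+)-gallocatechin
Product: 2 hexa-O-benzylgallocatechin
Conditions: BnBr (8 equiv), NaH (7 equiv, in portions), n-Bu4NI (cat.), DMF, −20 °C → rt, argon
Reagents that add atoms: benzyl bromide (BrCc1ccccc1)
Why: Williamson etherification in which benzyl bromide is present before the base, so that each phenoxide and finally the C3 alkoxide of ring F is O-benzylated as it forms; no stereocentre is touched.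

Step 2
Reactants: 2 hexa-O-benzylgallocatechin
Product: 3 8-bromo derivative
Conditions: NBS (1.0 equiv), CH2Cl2, −40 °C → 0 °C
Reagents that add atoms: N-bromosuccinimide (O=C1CCC(=O)N1Br)
Why: Electrophilic aromatic bromination, which in per-O-alkylated flavan-3-ols prefers C8 of ring D (flanked by O1 and one ether) over C6 (flanked by two benzyloxy groups); the bromine is a blocking group that leaves in step 9.

Step 3
Reactants: 3 8-bromo derivative
Product: 4 8-bromo-6-iodo derivative
Conditions: NIS (1.2 equiv), CF3CO2H (10 mol %), CH2Cl2/MeCN, 0 °C → rt, dark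
Reagents that add atoms: N-iodosuccinimide (O=C1CCC(=O)N1I)
Why: Electrophilic aromatic iodination at C6, the only free position of the phloroglucinol-type ring D, which remains far more electron-rich than ring E.

Step 4
Reactants: 4 8-bromo-6-iodo derivative, 5 4-(benzyloxy)-2-hydroxybenzaldehyde
Product: 8 ortho-hydroxybenzhydrol, via arylmagnesium chloride 6 (not isolated), via sodium formylphenoxide 7 (not isolated)
Conditions: 5, NaH (1.05 equiv), THF, 0 °C; 4, i-PrMgCl·LiCl (1.1 equiv), THF, −30 °C; combine, −30 °C → rt; aq. NH4Cl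
Reagents that add atoms: none
Why: Iodine–magnesium exchange is much faster at C–I than at C–Br, and the aryl Grignard reagent 6 adds to the aldehyde of the pre-formed phenoxide 7 (1,2-addition) so that no organometallic is spent on the phenol; the carbinol centre forms unselectively, which is immaterial because it becomes sp2 in step 7.

Step 5
Reactants: 9 3,4,5-tris(benzyloxy)benzaldehyde
Product: 10 3,4,5-tris(benzyloxy)benzonitrile
Conditions: I2 (1.1 equiv), aq. NH3 (28 %), THF, rt
Reagents that add atoms: ammonia (N)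
Why: Oxidative ammonolysis of an aldehyde, in which the aldimine formed with ammonia is N-iodinated and loses HI to give the nitrile.

Step 6
Reactants: 10 3,4,5-tris(benzyloxy)benzonitrile
Product: 13 secondary enamide, via bromomagnesium ketimide 11 (not isolated), via N-acetyl ketimine 12 (not isolated)
Conditions: MeMgBr (1.5 equiv), THF, 60 °C; then Ac2O (2 equiv), 0 °C → rt
Reagents that add atoms: methylmagnesium bromide (C[Mg]Br); acetic anhydride (CC(=O)OC(C)=O)
Why: Grignard addition to the nitrile gives the N-magnesio ketimine 11, N-acetylation gives 12, and 12 tautomerises to the conjugated enamide 13.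

Step 7
Reactants: 8 ortho-hydroxybenzhydrol, 13 secondary enamide
Product: 16 (4S)-4H-chromene, via ortho-quinone methide 14 (not isolated), via N,O-ketal 15 (not isolated)
Conditions: 13 (1.5 equiv), (R)-3,3'-bis(2,4,6-triisopropylphenyl)-1,1'-binaphthyl-2,2'-diyl hydrogen phosphate (10 mol %), 4 Å MS, CHCl3, 0 °C → rt; then pyridinium p-toluenesulfonate (20 mol %), 45 °C
Reagents that add atoms: none
Why: The phosphoric acid dehydrates 8 to the hydrogen-bonded (E)-ortho-quinone methide 14, the enamide 13 (N–H bound to P=O) adds with its terminal carbon to the methide carbon (C3–C4 bond), and the phenolic O1 then closes onto the N-acyliminium carbon C2 (O1–C2 bond) to give N,O-ketal 15, which pyridinium tosylate ionises with loss of acetamide to the 2-aryl oxocarbenium ion that loses the C3 proton to give 16. The closest known reaction type is the chiral-phosphoric-acid-catalysed addition of enamides and other enol-type nucleophiles to ortho-quinone methides generated from ortho-hydroxybenzhydrols, a formal inverse-electron-demand hetero-[4+2] cycloaddition. Ring C is closed as the six-membered ring of that formal [4+2], by 6-exo-trig attack of O1 on the iminium carbon after the intermolecular Michael step. The one new stereocentre kept in 16, C4 (S), is controlled by the chiral phosphate, which shields one face of the planar methide carbon in the bifunctional hydrogen-bonded assembly, while C2 of 15 is uncontrolled and is erased by the elimination. The step needs face selectivity at C4, which the catalyst and not the remote gallocatechin stereocentres must provide (the C4 epimer is a diastereomer, so the sense is read at once and the catalyst antipode is taken if required), and regioselectivity, which is secured because the enamide has a single nucleophilic carbon, O1 is the only free phenol and C8 of ring D is blocked. Only weak acids are used so that the acid-labile bond from C4 to ring D is not ionised.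

Step 8
Reactants: 16 (4S)-4H-chromene
Product: 18 protected 4-arylflavan-3-ol, via C3-alkylborane 17 (not isolated)
Conditions: BH3·THF (3 equiv), THF, 0 °C → rt; then 3 M NaOH, 30 % H2O2, 0 °C → rt
Reagents that add atoms: hydrogen peroxide (OO)
Why: Brown hydroboration–oxidation of the enol ether, in which boron adds to C3 (β to O1, distal to ring B) and hydrogen to C2 in a syn fashion from the face opposite the bulky C4 aryl group, so that oxidation with retention gives the 3-OH trans to the C4 aryl and, the hydrogen on C2 being cis to boron, trans to ring B as well, i.e. (2R,3S,4S).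

Step 9
Reactants: 18 protected 4-arylflavan-3-ol
Product: 19 robinetinidol-(4α→6)-gallocatechin
Conditions: H2 (1 atm), Pd(OH)2/C (20 wt %), Et3N (2 equiv), THF/MeOH/H2O, rt
Reagents that add atoms: none
Why: Catalytic hydrogenolysis cleaves the ten benzyl ethers and the C8–Br bond of ring D without touching a stereocentre, and triethylamine binds the HBr that would otherwise ionise the acid-labile interflavan bond.

**Compound list**

1 | (+)-gallocatechin, (2R,3S)-2-(3,4,5-trihydroxyphenyl)chromane-3,5,7-triol | O[C@H]1Cc2c(O)cc(O)cc2O[C@@H]1c1cc(O)c(O)c(O)c1 | starting material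

2 | (2R,3S)-3,5,7-tris(benzyloxy)-2-[3,4,5-tris(benzyloxy)phenyl]chromane | C(c1ccccc1)O[C@H]1Cc2c(OCc3ccccc3)cc(OCc3ccccc3)cc2O[C@@H]1c1cc(OCc2ccccc2)c(OCc2ccccc2)c(OCc2ccccc2)c1 | intermediate

3 | (2R,3S)-8-bromo-3,5,7-tris(benzyloxy)-2-[3,4,5-tris(benzyloxy)phenyl]chromane | C(c1ccccc1)O[C@H]1Cc2c(OCc3ccccc3)cc(OCc3ccccc3)c(Br)c2O[C@@H]1c1cc(OCc2ccccc2)c(OCc2ccccc2)c(OCc2ccccc2)c1 | intermediate

4 | (2R,3S)-8-bromo-6-iodo-3,5,7-tris(benzyloxy)-2-[3,4,5-tris(benzyloxy)phenyl]chromane | C(c1ccccc1)O[C@H]1Cc2c(OCc3ccccc3)c(I)c(OCc3ccccc3)c(Br)c2O[C@@H]1c1cc(OCc2ccccc2)c(OCc2ccccc2)c(OCc2ccccc2)c1 | intermediate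

5 | 4-(benzyloxy)-2-hydroxybenzaldehyde | O=Cc1ccc(OCc2ccccc2)cc1O | starting material

6 | [(2R,3S)-8-bromo-3,5,7-tris(benzyloxy)-2-[3,4,5-tris(benzyloxy)phenyl]chroman-6-yl]magnesium chloride (LiCl complex) | C(c1ccccc1)O[C@H]1Cc2c(OCc3ccccc3)c([Mg]Cl)c(OCc3ccccc3)c(Br)c2O[C@@H]1c1cc(OCc2ccccc2)c(OCc2ccccc2)c(OCc2ccccc2)c1 | intermediate

7 | sodium 5-(benzyloxy)-2-formylphenolate | [Na+].[O-]c1cc(OCc2ccccc2)ccc1C=O | intermediate

8 | [4-(benzyloxy)-2-hydroxyphenyl][(2R,3S)-8-bromo-3,5,7-tris(benzyloxy)-2-[3,4,5-tris(benzyloxy)phenyl]chroman-6-yl]methanol, both carbinol epimers | OC(c1ccc(OCc2ccccc2)cc1O)c1c(OCc2ccccc2)c(Br)c2O[C@H](c3cc(OCc4ccccc4)c(OCc4ccccc4)c(OCc4ccccc4)c3)[C@@H](OCc3ccccc3)Cc2c1OCc1ccccc1 | intermediate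

9 | 3,4,5-tris(benzyloxy)benzaldehyde | O=Cc1cc(OCc2ccccc2)c(OCc2ccccc2)c(OCc2ccccc2)c1 | starting material

10 | 3,4,5-tris(benzyloxy)benzonitrile | N#Cc1cc(OCc2ccccc2)c(OCc2ccccc2)c(OCc2ccccc2)c1 | intermediate

11 | N-(bromomagnesio) ketimine of 1-[3,4,5-tris(benzyloxy)phenyl]ethanone | CC(=N[Mg]Br)c1cc(OCc2ccccc2)c(OCc2ccccc2)c(OCc2ccccc2)c1 | intermediate

12 | N-{1-[3,4,5-tris(benzyloxy)phenyl]ethylidene}acetamide | CC(=O)N=C(C)c1cc(OCc2ccccc2)c(OCc2ccccc2)c(OCc2ccccc2)c1 | intermediate

13 | N-{1-[3,4,5-tris(benzyloxy)phenyl]ethenyl}acetamide | CC(=O)NC(=C)c1cc(OCc2ccccc2)c(OCc2ccccc2)c(OCc2ccccc2)c1 | intermediate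

14 | (6E)-3-(benzyloxy)-6-{[(2R,3S)-8-bromo-3,5,7-tris(benzyloxy)-2-[3,4,5-tris(benzyloxy)phenyl]chroman-6-yl]methylidene}cyclohexa-2,4-dien-1-one | O=C1C=C(OCc2ccccc2)C=C/C1=C\c1c(OCc2ccccc2)c(Br)c2O[C@H](c3cc(OCc4ccccc4)c(OCc4ccccc4)c(OCc4ccccc4)c3)[C@@H](OCc3ccccc3)Cc2c1OCc1ccccc1 | intermediate

15 | N-[(4S)-7-(benzyloxy)-4-[(2R,3S)-8-bromo-3,5,7-tris(benzyloxy)-2-[3,4,5-tris(benzyloxy)phenyl]chroman-6-yl]-2-[3,4,5-tris(benzyloxy)phenyl]chroman-2-yl]acetamide, both C2 epimers | C(c1ccccc1)Oc1ccc2c(c1)OC(NC(C)=O)(c1cc(OCc3ccccc3)c(OCc3ccccc3)c(OCc3ccccc3)c1)C[C@@H]2c1c(OCc2ccccc2)c(Br)c2O[C@H](c3cc(OCc4ccccc4)c(OCc4ccccc4)c(OCc4ccccc4)c3)[C@@H](OCc3ccccc3)Cc2c1OCc1ccccc1 | intermediate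

16 | (4S)-7-(benzyloxy)-4-[(2R,3S)-8-bromo-3,5,7-tris(benzyloxy)-2-[3,4,5-tris(benzyloxy)phenyl]chroman-6-yl]-2-[3,4,5-tris(benzyloxy)phenyl]-4H-chromene | C(c1ccccc1)Oc1ccc2c(c1)OC(c1cc(OCc3ccccc3)c(OCc3ccccc3)c(OCc3ccccc3)c1)=C[C@@H]2c1c(OCc2ccccc2)c(Br)c2O[C@H](c3cc(OCc4ccccc4)c(OCc4ccccc4)c(OCc4ccccc4)c3)[C@@H](OCc3ccccc3)Cc2c1OCc1ccccc1 | intermediate

17 | C3-borane of 16: boron on C3 trans to the aryl groups on C2 and C4, geometry as in 18 | C(c1ccccc1)Oc1ccc2c(c1)O[C@H](c1cc(OCc3ccccc3)c(OCc3ccccc3)c(OCc3ccccc3)c1)[C@@H](B)[C@@H]2c1c(OCc2ccccc2)c(Br)c2O[C@H](c3cc(OCc4ccccc4)c(OCc4ccccc4)c(OCc4ccccc4)c3)[C@@H](OCc3ccccc3)Cc2c1OCc1ccccc1 | intermediate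

18 | (2R,3S,4S)-7-(benzyloxy)-4-[(2R,3S)-8-bromo-3,5,7-tris(benzyloxy)-2-[3,4,5-tris(benzyloxy)phenyl]chroman-6-yl]-2-[3,4,5-tris(benzyloxy)phenyl]chroman-3-ol | C(c1ccccc1)Oc1ccc2c(c1)O[C@H](c1cc(OCc3ccccc3)c(OCc3ccccc3)c(OCc3ccccc3)c1)[C@@H](O)[C@@H]2c1c(OCc2ccccc2)c(Br)c2O[C@H](c3cc(OCc4ccccc4)c(OCc4ccccc4)c(OCc4ccccc4)c3)[C@@H](OCc3ccccc3)Cc2c1OCc1ccccc1 | intermediate

19 | robinetinidol-(4α→6)-gallocatechin, (2R,3S,4S)-4-[(2R,3S)-3,5,7-trihydroxy-2-(3,4,5-trihydroxyphenyl)chroman-6-yl]-2-(3,4,5-trihydroxyphenyl)chromane-3,7-diol | Oc1ccc2c(c1)O[C@H](c1cc(O)c(O)c(O)c1)[C@@H](O)[C@@H]2c1c(O)cc2c(c1O)C[C@H](O)[C@@H](c1cc(O)c(O)c(O)c1)O2 | target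

**Step count and risks**

Total step count: 9. Longest linear sequence: 7 steps (1, 2, 3, 4, 7, 8, 9); the enamide branch is 2 steps (5, 6).

Steps most likely to fail:

1. Step 7. The process at risk is face selection at the methide carbon: the di-ortho-substituted ring D crowds both faces and may not fit the catalyst pocket. The Michael addition may also be slow, with hydrolysis of the enamide by the released water competing. The fallback sets out from 8 and 9 and comes back at 18, with C4 set by boron-to-carbon alkenyl transfer and ring C still closed last, now by epoxide opening. Aldehyde 9 would be olefinated with bis(pinacolato)borylmethane and lithium 2,2,6,6-tetramethylpiperidide (boron–Wittig) to the (E)-alkenyl pinacol boronate F1. NaIO4/NH4OAc would cleave F1 to the (E)-alkenylboronic acid F2, and azeotropic esterification with ethanol would give the diethyl (E)-alkenylboronate F3. Benzhydrol 8, F3 and the appropriate enantiomer of 3,3'-dibromo-BINOL (15 mol %) in toluene with 4 Å MS should give the (S)-configured (E)-1,1,3-triarylpropene F4, by way of the boronate bound to the oxygen of 14 and intramolecular alkenyl transfer (BINOL-catalysed enantioselective alkenylboronate addition to ortho-quinone methides). Shi epoxidation of F4 with the L-fructose-derived enantiomer of the ketone catalyst and KHSO5 at pH 8 should give the (2S,3S)-trans-epoxide F5. Camphorsulfonic acid (cat.) in CH2Cl2 would then close F5 by 6-endo attack of the phenol at the benzylic carbon with inversion, giving 18 directly; steps 7 and 8 are bypassed.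

2. Step 4. The process at risk is the halogen–magnesium exchange (incomplete, or not selective for iodine over bromine) and the addition of the hindered aryl Grignard reagent to the phenoxide-deactivated aldehyde; the product may also ionise on work-up. The fallback sets out from 3 and comes back at 8 with the polarity reversed. Vilsmeier–Haack formylation of 3 (POCl3, DMF, 70 °C; C8 of ring D is blocked) would give the 6-carbaldehyde F6. Bromomagnesium 3-(benzyloxy)phenoxide F7, made from purchased 3-(benzyloxy)phenol and EtMgBr in toluene, would add to F6 ortho to its oxygen through a six-membered magnesium chelate (ortho-selective hydroxyalkylation of a magnesium phenoxide), at the position para to the benzyloxy group, to give 8. Step 3 is then not needed.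

3. Step 8. The process at risk is slow or face-unselective hydroboration of the hindered trisubstituted enol ether, or β-alkoxy elimination of the borane with opening of ring C. The fallback sets out from 16 and comes back at 18; it introduces the C3 oxygen by epoxidation and the C2 hydrogen by ionic reduction. Dimethyldioxirane (acetone, −40 °C) should epoxidise 16 anti to the C4 aryl group to give the 2,3-epoxide F8. Without isolation, Et3SiH and BF3·OEt2 at −78 °C would ionise F8 at C2 to the 2-aryl oxocarbenium ion, which takes up hydride axially so that ring B becomes equatorial (as in the silane reduction of aryl lactols to C-aryl glycosides), giving 18.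

**Further compounds**

F1 | step 7 | 2-[(E)-2-[3,4,5-tris(benzyloxy)phenyl]ethenyl]-4,4,5,5-tetramethyl-1,3,2-dioxaborolane | CC1(C)OB(/C=C/c2cc(OCc3ccccc3)c(OCc3ccccc3)c(OCc3ccccc3)c2)OC1(C)C

F2 | step 7 | (E)-2-[3,4,5-tris(benzyloxy)phenyl]ethenylboronic acid | OB(O)/C=C/c1cc(OCc2ccccc2)c(OCc2ccccc2)c(OCc2ccccc2)c1

F3 | step 7 | diethyl (E)-2-[3,4,5-tris(benzyloxy)phenyl]ethenylboronate | CCOB(OCC)/C=C/c1cc(OCc2ccccc2)c(OCc2ccccc2)c(OCc2ccccc2)c1

F4 | step 7 | 5-(benzyloxy)-2-[(1S,2E)-1-[(2R,3S)-8-bromo-3,5,7-tris(benzyloxy)-2-[3,4,5-tris(benzyloxy)phenyl]chroman-6-yl]-3-[3,4,5-tris(benzyloxy)phenyl]prop-2-en-1-yl]phenol | C(c1ccccc1)Oc1ccc(c(O)c1)[C@H](/C=C/c1cc(OCc2ccccc2)c(OCc2ccccc2)c(OCc2ccccc2)c1)c1c(OCc2ccccc2)c(Br)c2O[C@H](c3cc(OCc4ccccc4)c(OCc4ccccc4)c(OCc4ccccc4)c3)[C@@H](OCc3ccccc3)Cc2c1OCc1ccccc1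

F5 | step 7 | 5-(benzyloxy)-2-[(S)-[(2R,3S)-8-bromo-3,5,7-tris(benzyloxy)-2-[3,4,5-tris(benzyloxy)phenyl]chroman-6-yl][(2S,3S)-3-[3,4,5-tris(benzyloxy)phenyl]oxiran-2-yl]methyl]phenol | C(c1ccccc1)Oc1ccc(c(O)c1)[C@H]([C@@H]1O[C@H]1c1cc(OCc2ccccc2)c(OCc2ccccc2)c(OCc2ccccc2)c1)c1c(OCc2ccccc2)c(Br)c2O[C@H](c3cc(OCc4ccccc4)c(OCc4ccccc4)c(OCc4ccccc4)c3)[C@@H](OCc3ccccc3)Cc2c1OCc1ccccc1

F6 | step 4 | (2R,3S)-8-bromo-3,5,7-tris(benzyloxy)-2-[3,4,5-tris(benzyloxy)phenyl]chromane-6-carbaldehyde | C(c1ccccc1)O[C@H]1Cc2c(OCc3ccccc3)c(C=O)c(OCc3ccccc3)c(Br)c2O[C@@H]1c1cc(OCc2ccccc2)c(OCc2ccccc2)c(OCc2ccccc2)c1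

F7 | step 4 | bromomagnesium 3-(benzyloxy)phenoxide | Br[Mg]Oc1cccc(OCc2ccccc2)c1

F8 | step 8 | 2,3-epoxide of 16, epoxide oxygen on the face opposite the C4 aryl group | C(c1ccccc1)Oc1ccc2c(c1)O[C@@]1(c3cc(OCc4ccccc4)c(OCc4ccccc4)c(OCc4ccccc4)c3)O[C@H]1[C@@H]2c1c(OCc2ccccc2)c(Br)c2O[C@H](c3cc(OCc4ccccc4)c(OCc4ccccc4)c(OCc4ccccc4)c3)[C@@H](OCc3ccccc3)Cc2c1OCc1ccccc1
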